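## The problem

Compound 21 is a depside. The carboxyl carbon of ring A (a 2-heptyl-4,6-dimethoxybenzoyl unit) is esterified with the C4 oxygen of ring B, a 2-methoxy-6-pentylbenzoic acid whose own carboxyl group at C1 stays free. The molecule has no stereocenter and no double-bond geometry, so there is nothing for one stereocenter to control; the task is regiochemistry and telling like groups apart. Ring B is a tetrasubstituted benzene with pentyl (C6), carboxyl (C1) and methoxy (C2) on three neighbouring carbons, and its two phenolic oxygens must end up different: methylated at C2, acylated at C4. The two carboxyl groups must also be distinguished, and each is flanked by two ortho substituents, which slows any reaction at these carbonyl carbons. The aryl ester is the fragile element. It is an activated ester that hydroxide, alkoxides, amines and organometallic reagents cleave, so all strongly basic chemistry and all O-methylation must be finished before it is made, and the ring B acid must be released last under neutral conditions. The feature that opens a short path is the sequence C6-pentyl, C1-carboxyl, C2-methoxy in ring B with the C4 oxygen meta to both C2 and C6. This is the pattern left when a carbon nucleophile and CO2 add across a C1–C6 aryne bond that has the methoxy-bearing C2 as its neighbour, and such an aryne comes from a 1,3,5-trisubstituted benzene carrying chlorine at C6. Ring A repeats the alkyl/carboxyl/methoxy sequence but has two identical methoxy groups, so ordinary electrophilic substitution is enough there.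

## Retrosynthesis

**21 from 20.** The last bond cut is the O–CH2 bond of a benzyl ester on the ring B carboxyl. The acid has to be masked while the depside ester is made, or mixed anhydrides would form. It must then be unmasked without base or nucleophile, which rules out simple alkyl esters because saponification would attack the less hindered depside link first. Hydrogenolysis of benzyl ester 20 is neutral and leaves aryl esters and aryl ethers alone.

**20 from 18 and 12.** Cutting the acyl C–O bond of the depside divides the molecule into two halves of similar size, acid 18 (activated as chloride 19) and phenol 12, which makes the route convergent. The alternative of building either ring with the ester already in place would expose the ester to enolate or organometallic chemistry. The forward reaction asks a di-ortho-substituted aroyl chloride to acylate a phenol that is unhindered but deactivated by its para ester.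

**12 from 11 and 10.** These are protecting-group changes only: the O–Si bond of a silyl ether at C4 and the benzyl ester at C1. The order is chosen so that the carboxylate is alkylated while the C4 oxygen is still silylated, which removes any question of O-benzylation at the phenol. The silyl group then leaves under buffered, non-hydrolytic conditions that spare the benzyl ester.

**10 from 2, 4 and 5.** Both carbon substituents of ring B are removed at once: the C6–pentyl bond and the C1–carboxyl bond. Chloroarene 2 is lithiated to 6, which loses LiCl to give aryne 7; pentyllithium 4 adds to give aryllithium 8, and CO2 5 gives carboxylate 9. The neighbouring disconnections are weaker. Carboxylating a 5-pentylresorcinol derivative gives two free phenols that then need to be told apart. Directed lithiation of an arene that already carries the pentyl group has no clear preference between the two positions ortho to methoxy. In 2 the chlorine acidifies the adjacent C–H, marks the carbon that receives the pentyl group and serves as the leaving group. The precursor is a benzene with three heteroatom substituents and no carbon substituent. The forward step must lithiate at one site only, add the nucleophile at one aryne carbon only, and capture CO2 cleanly.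

**2 from 1, and 4 from 3.** Silyl ether 2 comes from phenol 1, which already has the two ring B oxygens differentiated (one methyl ether, one free hydroxyl) and the chlorine meta to both. Pentyllithium 4 comes from chloride 3 by reductive lithiation. Both are single, routine operations.

**18 from 17, 15, 13 and 14.** In ring A the carboxyl carbon is traced back to the formyl group of aldehyde 17, placed on 15 by electrophilic substitution at the carbon ortho to heptyl and para to a methoxy group. The aryl–heptyl bond of 15 is cut to bromide 13 and Grignard reagent 14. The aryne route is not carried over to ring A: with two methoxy groups the ring proton between them would compete for the base and has no leaving group beside it. In 2 that position is shielded by the silyl ether.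

## Roads not taken

**Alternative 1:** Ring A is unravelled at its C1–C2 bond into a linear 3,5,7-trioxotetradecanoyl chain already esterified to the C4 oxygen of ring B. The precursor is the triketo ester A1, benzyl 2-methoxy-6-pentyl-4-[(3,5,7-trioxotetradecanoyl)oxy]benzoate. In the forward direction, aldol addition of chain C2 to the C7 ketone, dehydration and enolisation would close ring A and give the dihydroxy depside A2, which two O-methylations would convert into 20.
- Merits: the ester bond is made with an unhindered acyclic acyl donor, so the slow acylation of step 9 is avoided, and the whole ring A substitution pattern appears in one event.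
- Weak points: A1 is an aryl ester of a β-keto acid. Closure of the C5 enol oxygen onto C1 with loss of phenol 12 to give pyrone A3 is the familiar competing mode, and a phenoxide leaving group favours it. A2 then needs methylation of a hydroxyl chelated to the ester carbonyl, which calls for base and heat with the depside link already present. Phenol 12 must still be made, so this road replaces only steps 6 to 9, and the masked triketide needs its own multistep preparation.
- Comparison: this road is better on the esterification itself. The chosen plan sets against that the fact that both ring A methoxy groups are in place before the fragile ester exists, and that its ring A steps are routine.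

**Alternative 2:** Ring B is cut at C1–C6 and C2–C3. The two building blocks are the enone A4, which is (E)-non-3-en-2-one, and the malonate A5, which is dibenzyl malonate. The anion of A5 would add to C4 of A4, and the methyl ketone enolate of the adduct would then close the ring by Claisen condensation onto one benzyl ester to give dione A6. Dehydrogenation would give the dihydroxy benzoate A7, benzyl 2,4-dihydroxy-6-pentylbenzoate.
- Merits: A4 and A5 are cheap acyclic materials, no cryogenic organolithium chemistry is needed, the sequence should scale well, and the benzyl ester arrives already installed.
- Weak points: A7 has two free phenols, and the target needs methyl at O2 and acyl at O4. The O2 hydroxyl is chelated and the less reactive of the two. Either O4 is protected, O2 methylated and O4 released (three steps to reach 12), or O4 is acylated first and the chelated O2 is methylated with base in the presence of the depside ester. The aromatisation of the β-keto ester dione A6 by halogenation and elimination also risks ring halogenation.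
- Comparison: about five steps to 12, against four in the longest line of the chosen plan plus one reagent preparation. The gap is small, and on scale this road is arguably the more robust. The chosen plan sets against it that the oxygen differentiation comes with starting material 1 and is never in question, and that both carbon–carbon bonds of ring B form in one flask without any adjustment of ring oxidation level.

**Alternative 3:** Ring B is cut at C3–C4 and C5–C6. Pyrone A8, which is benzyl 4-methoxy-6-oxo-2-pentyl-6H-pyran-3-carboxylate, and ketene acetal A9 would combine in a (4+2) cycloaddition. Decarboxylative extrusion of the lactone bridge and loss of the silyloxy group would give phenol A10, which is identical with 12.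
- Merits: methoxy, benzyl ester and pentyl are fixed by the pyrone, and the polarity of the partners directs the nucleophilic CH2 of A9 to the pentyl-bearing pyrone carbon. No protecting-group change is needed between ring formation and 12, whereas the chosen plan spends steps 1, 4 and 5 on this. In that respect this road is better.
- Weak points: A8 is not a catalogue compound. It would need construction of a 4-hydroxypyrone bearing the ester, then an O-methylation that must pick the C4 hydroxyl over the ring carbonyl oxygen. The 4-methoxy donor lowers the electron demand of the diene, and the substituted terminus is hindered. A9 is hydrolytically labile and can add in a conjugate sense and open the lactone without closing the ring.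
- Comparison: with the pyrone synthesis counted, the total would not be lower. Both roads meet at 12 and share the same end game. The chosen plan sets against the saved protecting-group steps a commercial benzene starting material and a skeleton-building step of a known reaction type.

Key step: step 3

## Route

Assumption: 3-chloro-5-methoxyphenol, 1-bromo-3,5-dimethoxybenzene and heptylmagnesium bromide (ether solution) are taken as purchased; pentyllithium is prepared because it is not a routine catalogue reagent.

Step 1
Reactants: 1 3-chloro-5-methoxyphenol
Product: 2 (3-chloro-5-methoxyphenoxy)triisopropylsilane
Conditions: iPr3SiCl, imidazole, DMF, rt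
Reagents that add atoms: triisopropylsilyl chloride, CC(C)[Si](Cl)(C(C)C)C(C)C
Why: Standard silylation of a phenol with a silyl chloride and imidazole; the triisopropylsilyl group is chosen because it survives alkyllithium reagents, coordinates lithium poorly and shields both of its ortho positions.

Step 2
Reactants: 3 1-chloropentane
Product: 4 pentyllithium
Conditions: Li (1% Na) dispersion, hexane, 40 °C; filtered and titrated
Reagents that add atoms: lithium metal, [Li]
Why: Reductive lithiation of a primary alkyl chloride with lithium metal in a hydrocarbon, the standard preparation of n-alkyllithium reagents; LiCl is insoluble and is filtered off.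

Step 3
Reactants: 2 (3-chloro-5-methoxyphenoxy)triisopropylsilane; 4 pentyllithium; 5 carbon dioxide
Product: 10 2-methoxy-6-pentyl-4-(triisopropylsilyloxy)benzoic acid, via chloroaryllithium 6 (not isolated), via aryne 7 (not isolated), via pentylated aryllithium 8 (not isolated), via lithium carboxylate 9 (not isolated)
Conditions: 4 (3 equiv), THF–hexane, −78 °C, then −78 to −20 °C; CO2 (5), −78 °C to rt; 1 M HCl
Reagents that add atoms: none
Why: Tandem aryne carbolithiation–carboxylation: pentyllithium 4 removes the ring proton of 2 that is flanked by chlorine and methoxy, the most acidic C–H and the one to which the methoxy oxygen guides the base, giving chloroaryllithium 6, which persists at −78 °C. On warming, 6 loses LiCl to give aryne 7, whose triple bond (the future ring B C1–C6 bond) lies beside the methoxy group. A second equivalent of 4 adds at the aryne carbon remote from methoxy (future C6), because the inductively withdrawing methoxy group distorts the aryne toward attack there and the carbanion of 8 develops ortho to oxygen, where induction and Li–O chelation stabilise it. CO2 5 carboxylates 8 at the future C1 to give lithium carboxylate 9, and acidification releases 10, so the C6–pentyl and C1–carboxyl bonds form in one flask. The closest known reaction type is the tandem addition of alkyllithium reagents to 3-methoxybenzynes generated from 3-haloanisoles, with carboxylation of the 2-lithio intermediate to 6-alkyl-2-methoxybenzoic acids. No ring closes and no stereocenter forms. Two selectivities are needed: the site of lithiation, secured by the chlorine–methoxy pocket and by the bulky, poorly coordinating triisopropylsilyl ether, and the site of carbon–carbon bond formation, secured by the methoxy group next to the triple bond. Excess 4 keeps aryllithium 8 from competing for 7, and the aryl chloride resists halogen–lithium exchange, so deprotonation is the only entry.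

Step 4
Reactants: 10 2-methoxy-6-pentyl-4-(triisopropylsilyloxy)benzoic acid
Product: 11 benzyl 2-methoxy-6-pentyl-4-(triisopropylsilyloxy)benzoate
Conditions: BnBr, KHCO3, DMF, rt
Reagents that add atoms: benzyl bromide, BrCc1ccccc1
Why: SN2 alkylation of the carboxylate by benzyl bromide, which is insensitive to the two ortho substituents that would block esterification at the carbonyl carbon; the weak base KHCO3 ionises only the acid and leaves the aryl silyl ether intact.

Step 5
Reactants: 11 benzyl 2-methoxy-6-pentyl-4-(triisopropylsilyloxy)benzoate
Product: 12 benzyl 4-hydroxy-2-methoxy-6-pentylbenzoate
Conditions: Bu4NF, AcOH, THF, 0 °C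
Reagents that add atoms: none
Why: Fluoride-induced cleavage of the aryl silyl ether, driven by Si–F bond formation; acetic acid buffers the phenoxide so that the hindered benzyl ester is not attacked.

Step 6
Reactants: 13 1-bromo-3,5-dimethoxybenzene; 14 heptylmagnesium bromide
Product: 15 1-heptyl-3,5-dimethoxybenzene
Conditions: NiCl2(dppp) (2 mol %; dppp = 1,3-bis(diphenylphosphino)propane), Et2O, reflux
Reagents that add atoms: none
Why: Kumada–Tamao–Corriu coupling of an aryl bromide with a primary alkyl Grignard reagent; the chelating diphosphine on the divalent nickel precatalyst makes reductive elimination faster than β-hydride elimination, so the unbranched heptyl chain is transferred.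

Step 7
Reactants: 15 1-heptyl-3,5-dimethoxybenzene
Product: 17 2-heptyl-4,6-dimethoxybenzaldehyde, via iminium chloride 16 (not isolated)
Conditions: POCl3, DMF, 0 to 60 °C; then ice–water
Reagents that add atoms: N,N-dimethylformamide, CN(C)C=O; water, O
Why: Vilsmeier–Haack formylation; the chloroiminium electrophile attacks the ring carbon ortho to heptyl, which is para to one methoxy group and ortho to the other, in preference to the carbon between the two methoxy groups, and iminium salt 16 is hydrolysed on work-up.

Step 8
Reactants: 17 2-heptyl-4,6-dimethoxybenzaldehyde
Product: 18 2-heptyl-4,6-dimethoxybenzoic acid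
Conditions: NaClO2, NaH2PO4, 2-methylbut-2-ene, t-BuOH–H2O, rt
Reagents that add atoms: sodium chlorite, [Na+].[O-]Cl=O
Why: Pinnick oxidation of the aldehyde to the acid; chlorous acid does not attack the electron-rich ring, and the excess alkene removes the hypochlorous acid that would otherwise chlorinate it.

Step 9
Reactants: 18 2-heptyl-4,6-dimethoxybenzoic acid; 12 benzyl 4-hydroxy-2-methoxy-6-pentylbenzoate
Product: 20 benzyl 4-[(2-heptyl-4,6-dimethoxybenzoyl)oxy]-2-methoxy-6-pentylbenzoate, via acid chloride 19 (not isolated)
Conditions: (COCl)2, DMF (cat.), CH2Cl2, 0 °C to rt, concentrate; then 12, Et3N, DMAP (cat.), CH2Cl2, 0 °C to rt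
Reagents that add atoms: none
Why: Acid chloride formation with oxalyl chloride under DMF catalysis, then DMAP-catalysed acylation of the unhindered phenol 12; the ring B carboxyl is masked as the benzyl ester, so the phenol is the only nucleophile and no mixed anhydride can form.

Step 10
Reactants: 20 benzyl 4-[(2-heptyl-4,6-dimethoxybenzoyl)oxy]-2-methoxy-6-pentylbenzoate
Product: 21 4-[(2-heptyl-4,6-dimethoxybenzoyl)oxy]-2-methoxy-6-pentylbenzoic acid
Conditions: H2 (1 atm), 10% Pd/C, EtOAc, rt
Reagents that add atoms: none
Why: Hydrogenolysis of the benzyl ester over palladium on carbon under neutral conditions in a non-nucleophilic solvent; aryl esters, aryl methyl ethers and alkyl chains are inert, so the depside link survives and the free acid is released.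

## Compound list

1 | 3-chloro-5-methoxyphenol | COc1cc(O)cc(Cl)c1 | starting material
2 | (3-chloro-5-methoxyphenoxy)triisopropylsilane | COc1cc(Cl)cc(O[Si](C(C)C)(C(C)C)C(C)C)c1 | intermediate
3 | 1-chloropentane | CCCCCCl | starting material
4 | pentyllithium | [Li]CCCCC | intermediate
5 | carbon dioxide | O=C=O | starting material
6 | (2-chloro-6-methoxy-4-triisopropylsilyloxyphenyl)lithium | COc1cc(O[Si](C(C)C)(C(C)C)C(C)C)cc(Cl)c1[Li] | intermediate (not isolated)
7 | 3-methoxy-5-(triisopropylsilyloxy)benzyne (1,2-didehydro-3-methoxy-5-triisopropylsilyloxybenzene) | COC1=CC(O[Si](C(C)C)(C(C)C)C(C)C)=CC#C1 | intermediate (not isolated)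
8 | (2-methoxy-6-pentyl-4-triisopropylsilyloxyphenyl)lithium | CCCCCc1cc(O[Si](C(C)C)(C(C)C)C(C)C)cc(OC)c1[Li] | intermediate (not isolated)
9 | lithium 2-methoxy-6-pentyl-4-(triisopropylsilyloxy)benzoate | CCCCCc1cc(O[Si](C(C)C)(C(C)C)C(C)C)cc(OC)c1C(=O)[O-].[Li+] | intermediate (not isolated)
10 | 2-methoxy-6-pentyl-4-(triisopropylsilyloxy)benzoic acid | CCCCCc1cc(O[Si](C(C)C)(C(C)C)C(C)C)cc(OC)c1C(=O)O | intermediate
11 | benzyl 2-methoxy-6-pentyl-4-(triisopropylsilyloxy)benzoate | CCCCCc1cc(O[Si](C(C)C)(C(C)C)C(C)C)cc(OC)c1C(=O)OCc1ccccc1 | intermediate
12 | benzyl 4-hydroxy-2-methoxy-6-pentylbenzoate | CCCCCc1cc(O)cc(OC)c1C(=O)OCc1ccccc1 | intermediate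
13 | 1-bromo-3,5-dimethoxybenzene | COc1cc(Br)cc(OC)c1 | starting material
14 | heptylmagnesium bromide | CCCCCCC[Mg]Br | starting material
15 | 1-heptyl-3,5-dimethoxybenzene | CCCCCCCc1cc(OC)cc(OC)c1 | intermediate
16 | N-[(2-heptyl-4,6-dimethoxyphenyl)methylidene]-N-methylmethanaminium chloride | CCCCCCCc1cc(OC)cc(OC)c1C=[N+](C)C.[Cl-] | intermediate (not isolated)
17 | 2-heptyl-4,6-dimethoxybenzaldehyde | CCCCCCCc1cc(OC)cc(OC)c1C=O | intermediate
18 | 2-heptyl-4,6-dimethoxybenzoic acid | CCCCCCCc1cc(OC)cc(OC)c1C(=O)O | intermediate
19 | 2-heptyl-4,6-dimethoxybenzoyl chloride | CCCCCCCc1cc(OC)cc(OC)c1C(Cl)=O | intermediate (not isolated)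
20 | benzyl 4-[(2-heptyl-4,6-dimethoxybenzoyl)oxy]-2-methoxy-6-pentylbenzoate | CCCCCCCc1cc(OC)cc(OC)c1C(=O)Oc1cc(CCCCC)c(C(=O)OCc2ccccc2)c(OC)c1 | intermediate
21 | 4-[(2-heptyl-4,6-dimethoxybenzoyl)oxy]-2-methoxy-6-pentylbenzoic acid | CCCCCCCc1cc(OC)cc(OC)c1C(=O)Oc1cc(CCCCC)c(C(=O)O)c(OC)c1 | target

## Step count and least certain steps

Total step count: 10. Longest linear sequence: 6 steps (steps 1, 3, 4, 5, 9, 10).

**Step 3 (key step).** The most likely loss is at the aryne stage. Aryllithium 8 accumulates and can compete with pentyllithium for aryne 7, leading to biaryl oligomerisation. A further leak is over-addition of excess pentyllithium to carboxylate 9 if the carboxylation mixture warms. A smaller risk is lithiation outside the chlorine–methoxy pocket, which would end in carboxylation without pentyl transfer. The fallback separates the two bond formations and avoids the aryne. It sets out from 2, which is lithiated at −78 °C with n-BuLi to 6 and carboxylated at that temperature, before LiCl is lost, to give 2-chloro-6-methoxy-4-(triisopropylsilyloxy)benzoic acid F1. Benzylation (BnBr, KHCO3, DMF) gives benzyl 2-chloro-6-methoxy-4-(triisopropylsilyloxy)benzoate F2. Negishi coupling of its ester-activated aryl chloride with pentylzinc bromide (Pd(OAc)2, the ligand 2-dicyclohexylphosphino-2',6'-dimethoxybiphenyl, THF, 60 °C) installs the pentyl group at the carbon that carried chlorine. The fallback comes back to the route at 11.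

**Step 9.** Acyl transfer from the di-ortho-substituted aroyl chloride 19 to phenol 12, which its para ester deactivates, may be slow, so hydrolysis of 19 by adventitious water or decomposition on forcing could outrun ester formation. The fallback changes the mode of activation from addition–elimination to an acylium pathway. It sets out from 18 and 12, which are treated together with trifluoroacetic anhydride in toluene at rt. The mixed anhydride 2-heptyl-4,6-dimethoxybenzoic trifluoroacetic anhydride F3 ionises readily because the ortho and para methoxy groups stabilise the linear acylium ion, which is not subject to the steric shielding of a tetrahedral intermediate. Capture by 12 brings the fallback back to the route at 20.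

**Step 7.** Some formylation at the ring carbon between the two methoxy groups, or incomplete conversion beside the heptyl chain, would give material that is hard to separate. The fallback replaces formylation and oxidation by halogenation and carboxylation. It sets out from 15, which N-bromosuccinimide in MeCN at 0 °C should brominate ortho to the alkyl chain and para to a methoxy group, the usual site for 5-alkylresorcinol dimethyl ethers, giving 2-bromo-1-heptyl-3,5-dimethoxybenzene F4. Bromine–lithium exchange (n-BuLi, THF, −78 °C) gives (2-heptyl-4,6-dimethoxyphenyl)lithium F5, and CO2 followed by acidic work-up brings the fallback back to the route at 18, bypassing 17 and step 8.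

**Step 6.** β-Hydride elimination from the heptylnickel intermediate would cause reduction of 13 and chain isomerisation, and homocoupling of either partner is possible. The fallback uses a coupling partner without β-hydrogens on the metal-bound carbon. It sets out from 13, which undergoes Sonogashira coupling with hept-1-yne (PdCl2(PPh3)2, CuI, Et3N, 60 °C) to give 1-(hept-1-yn-1-yl)-3,5-dimethoxybenzene F6. Hydrogenation (H2, Pd/C, EtOAc) saturates the triple bond and brings the fallback back to the route at 15.

## Further compounds

F1 | step 3 | 2-chloro-6-methoxy-4-(triisopropylsilyloxy)benzoic acid | COc1cc(O[Si](C(C)C)(C(C)C)C(C)C)cc(Cl)c1C(=O)O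
F2 | step 3 | benzyl 2-chloro-6-methoxy-4-(triisopropylsilyloxy)benzoate | COc1cc(O[Si](C(C)C)(C(C)C)C(C)C)cc(Cl)c1C(=O)OCc1ccccc1
F3 | step 9 | 2-heptyl-4,6-dimethoxybenzoic trifluoroacetic anhydride | CCCCCCCc1cc(OC)cc(OC)c1C(=O)OC(=O)C(F)(F)F
F4 | step 7 | 2-bromo-1-heptyl-3,5-dimethoxybenzene | CCCCCCCc1cc(OC)cc(OC)c1Br
F5 | step 7 | (2-heptyl-4,6-dimethoxyphenyl)lithium | CCCCCCCc1cc(OC)cc(OC)c1[Li]
F6 | step 6 | 1-(hept-1-yn-1-yl)-3,5-dimethoxybenzene | CCCCCC#Cc1cc(OC)cc(OC)c1
A1 | alternative 1 | benzyl 2-methoxy-6-pentyl-4-[(3,5,7-trioxotetradecanoyl)oxy]benzoate | CCCCCCCC(=O)CC(=O)CC(=O)CC(=O)Oc1cc(CCCCC)c(C(=O)OCc2ccccc2)c(OC)c1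
A2 | alternative 1 | benzyl 4-[(2-heptyl-4,6-dihydroxybenzoyl)oxy]-2-methoxy-6-pentylbenzoate | CCCCCCCc1cc(O)cc(O)c1C(=O)Oc1cc(CCCCC)c(C(=O)OCc2ccccc2)c(OC)c1
A3 | alternative 1 | 4-hydroxy-6-(2-oxononyl)-2H-pyran-2-one | CCCCCCCC(=O)CC1=CC(O)=CC(=O)O1
A4 | alternative 2 | (E)-non-3-en-2-one | CCCCC/C=C/C(C)=O
A5 | alternative 2 | dibenzyl malonate | O=C(CC(=O)OCc1ccccc1)OCc1ccccc1
A6 | alternative 2 | benzyl trans-2,4-dioxo-6-pentylcyclohexane-1-carboxylate (racemic, one enantiomer drawn) | CCCCC[C@@H]1CC(=O)CC(=O)[C@H]1C(=O)OCc1ccccc1
A7 | alternative 2 | benzyl 2,4-dihydroxy-6-pentylbenzoate | CCCCCc1cc(O)cc(O)c1C(=O)OCc1ccccc1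
A8 | alternative 3 | benzyl 4-methoxy-6-oxo-2-pentyl-6H-pyran-3-carboxylate | CCCCCC1=C(C(=O)OCc2ccccc2)C(OC)=CC(=O)O1
A9 | alternative 3 | 1,1-bis(trimethylsilyloxy)ethene | C=C(O[Si](C)(C)C)O[Si](C)(C)C
A10 | alternative 3 | benzyl 4-hydroxy-2-methoxy-6-pentylbenzoate (identical with 12) | CCCCCc1cc(O)cc(OC)c1C(=O)OCc1ccccc1
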